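The earlier runs and the new flask are simulated from invented constants; scatter was added.

Reciprocal days come first: Z has two exits, each a rate per Z. Ring closure is first order; dimerisation speeds up with the charge.

| flask | Z | remark | time |
|---|---|---|---|
| ash | 0.14 M | run made earlier |  |
| alder | 0.22 M | run made earlier |  |
| flask | 0.10 M |  | 4.0 d |

| run | time / d | G / % | Z / % |
|---|---|---|---|
| ash | 0.0625 | 17.9 | 36.7 |
| ash | 0.167 | 28.3 | 13.6 |
| ash | 0.333 | 26.8 | 3.4 |
| ash | 0.833 | 16.2 | 0.9 |
| ash | 1.67 | 5.7 | 0 |
| ash | 4.00 | 1.3 | 0 |
| alder | 0.0625 | 17.1 | 28.7 |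
| alder | 0.167 | 21.6 | 8.2 |
| alder | 0.333 | 21.4 | 3.9 |
| alder | 0.833 | 11.6 | 0 |
| alder | 1.67 | 4.1 | 0 |
| alder | 4.00 | 0 | 0.2 |

(scatter of a reading: 1 percentage point)

- time up to 4.0 d at which G stands highest
- the amount of G, in percent of the Z charged, at that time

At a fixed time, the reciprocal of the Z fraction is a straight line in the charge, and its intercept, 1.40 at the first readings, is closure by itself. I read from it a closure time τc of 0.187 d. The slope gives this flask a starting dimerisation time τd of 0.0781 d, shorter than τc. Their ratio r = τc/τd, the selectivity factor, reads 2.40 for this flask.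

Of the Z charged, the share that closes to G tends to one as r nears zero and to about ln r over r at large r. The integral joins both ends: the ring share Y, the logarithm of one plus r divided by r, comes by my reading to 51.0 % for this flask. Ash has Y = 43.8 %, and its highest G reading, 28.3 %, is 0.646 of that. Keeping that fraction, I expect G to peak at 32.9 % in this flask, between the ash reading times 0.167 d and 0.333 d.

The forecast says 34 % at 0.27 d, with an “ultimate G without decay” of 50 %.

The flask gives 32.7 % at 0.255 d.

    G → L (k = 0.0620 h⁻¹)
    Z → G (k = 0.220 h⁻¹)
    2 Z → D (k = 2.70 M⁻¹ h⁻¹)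

With 0.060 M of Z, r falls with the charge to 1.44, so Y is 61.9 % and the ash fraction of it is 40.0 %. That neighbouring flask reaches 39.2 % of G and ends with L at 61.3 %.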